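Labels: ring A = chromone arene, ring B = pyrone, ring C = isochromanone arene, ring D = lactone. Isochromanone atoms are unprimed and chromone atoms primed.
Cuts: (a) three O–alkyl bonds (two isopropyl ethers on ring C and the 5'-O-methyl). (b) C4a–C4 and O2–C1 of ring D together, giving a diarylmethane benzoic acid and (R)-propylene oxide. (c) O1'–C2', C2'–C3' and C4'–C4a' of ring B, giving a phenol. (d) The bond from the bridge CH2 to C5, giving an aryl iodide and an aldehyde.
Enabling feature: ring D (C1, O2, C3, C4, C4a, C8a) hangs on C8a of a benzoic acid. Its ortho positions are C8, which bears oxygen, and C4a, the only C–H. The unit C4–C3(CH3)–O2 is one propylene oxide opened at its CH2.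
Forward order: rings A and C are bought and joined through the bridge carbon (steps 1–5). Ring B is closed on ring A (steps 6–7), the acid is freed (step 8), ring D is closed (step 9) and the phenols are unmasked (step 10).
Stereochemistry: the only stereocentre, C3 (R), is bought with the epoxide. The C–C bond forms at the epoxide CH2, so the C3–O bond is never broken.

Key step: step 9

Remark: methyl 2,4-dihydroxy-3-methylbenzoate, 4-hydroxy-2,6-dimethoxybenzaldehyde and (R)-propylene oxide are taken as catalogue compounds. The ester is otherwise one Fischer esterification away from 2,4-dihydroxy-3-methylbenzoic acid.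

Step 1
Reactants: 1 methyl 2,4-dihydroxy-3-methylbenzoate
Product: 2 methyl 2,4-dihydroxy-5-iodo-3-methylbenzoate
Conditions: NIS (1.05 equiv), MeCN, 0 °C → rt
Reagents that add atoms: N-iodosuccinimide, O=C1CCC(=O)N1I
Why: Electrophilic aromatic iodination, in which C5 (ortho to the 4-OH, para to the 2-OH) is the only activated free position, whereas C6 is meta to both hydroxyls and ortho to the ester.

Step 2
Reactants: 2 methyl 2,4-dihydroxy-5-iodo-3-methylbenzoate
Product: 3 methyl 5-iodo-2,4-diisopropoxy-3-methylbenzoate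
Conditions: 2-bromopropane (4 equiv), K2CO3 (4 equiv), DMF, 70 °C
Reagents that add atoms: 2-bromopropane, CC(C)Br
Why: Double Williamson etherification, with isopropyl ethers chosen because they withstand Grignard, hydrogenolysis, BF3, base and palladium conditions yet fall to BCl3 while unchelated aryl methyl ethers stay.

Step 3
Reactants: 4 4-hydroxy-2,6-dimethoxybenzaldehyde
Product: 5 4-(benzyloxy)-2,6-dimethoxybenzaldehyde
Conditions: BnBr (1.1 equiv), K2CO3, DMF, rt
Reagents that add atoms: benzyl bromide, BrCc1ccccc1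
Why: Williamson etherification masks the phenol, which would quench the Grignard reagent and deactivate the aldehyde as its phenoxide, with a group that leaves in the same hydrogenolysis that later removes the carbinol oxygen.

Step 4
Reactants: 3 methyl 5-iodo-2,4-diisopropoxy-3-methylbenzoate; 5 4-(benzyloxy)-2,6-dimethoxybenzaldehyde
Product: 7 methyl 5-{[4-(benzyloxy)-2,6-dimethoxyphenyl](hydroxy)methyl}-2,4-diisopropoxy-3-methylbenzoate (racemic), via arylmagnesium chloride 6 (not isolated)
Conditions: 3, iPrMgCl·LiCl (1.05 equiv), THF, −20 °C; then 5, −20 → 0 °C; aq. NH4Cl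
Reagents that add atoms: none
Why: Iodine–magnesium exchange followed by Grignard 1,2-addition, in which the exchange outruns attack on the electron-rich ortho-alkoxy methyl ester at low temperature, the aldehyde is the most electrophilic carbonyl present, and the new carbinol centre forms racemic and is erased in step 5.

Step 5
Reactants: 7 methyl 5-{[4-(benzyloxy)-2,6-dimethoxyphenyl](hydroxy)methyl}-2,4-diisopropoxy-3-methylbenzoate
Product: 8 methyl 5-(4-hydroxy-2,6-dimethoxybenzyl)-2,4-diisopropoxy-3-methylbenzoate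
Conditions: H2 (1 atm), 10% Pd/C, EtOAc–AcOH, rt
Reagents that add atoms: none
Why: Catalytic hydrogenolysis cleaves both the O-benzyl ether and the doubly benzylic, donor-activated C–OH bond (debenzylation gives a 4-hydroxybenzhydrol that ionises readily in AcOH), while the isopropyl ethers, methyl ethers and ester are inert.

Step 6
Reactants: 8 methyl 5-(4-hydroxy-2,6-dimethoxybenzyl)-2,4-diisopropoxy-3-methylbenzoate
Product: 9 methyl 5-(3-acetyl-4-hydroxy-2,6-dimethoxybenzyl)-2,4-diisopropoxy-3-methylbenzoate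
Conditions: Ac2O (2 equiv), BF3·OEt2 (3 equiv), 0 → 50 °C; then MeOH–H2O, 60 °C
Reagents that add atoms: acetic anhydride, CC(=O)OC(C)=O
Why: Friedel–Crafts/Fries-type ortho-acetylation of a phloroglucinol-type phenol, in which the two free positions of ring A are equivalent and both ortho to the OH, ring C offers only a deactivated C–H, and the difluoroboron chelate of the o-hydroxy ketone holds back a second acylation.

Step 7
Reactants: 9 methyl 5-(3-acetyl-4-hydroxy-2,6-dimethoxybenzyl)-2,4-diisopropoxy-3-methylbenzoate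
Product: 11 methyl 5-[(5,7-dimethoxy-2-methyl-4-oxo-4H-chromen-6-yl)methyl]-2,4-diisopropoxy-3-methylbenzoate, via beta-diketone 10 (not isolated)
Conditions: NaH (5 equiv), MeOAc, THF, reflux; then conc. HCl, MeOH, reflux
Reagents that add atoms: methyl acetate, COC(C)=O
Why: Crossed Claisen condensation of the ketone enolate with methyl acetate (matched to the methyl ester so that no ester scrambling arises) and acid cyclodehydration, the classical 2-methylchromone synthesis, in which the single free phenol fixes O1' and so places the bridge at C6' and not C8'.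

Step 8
Reactants: 11 methyl 5-[(5,7-dimethoxy-2-methyl-4-oxo-4H-chromen-6-yl)methyl]-2,4-diisopropoxy-3-methylbenzoate
Product: 12 5-[(5,7-dimethoxy-2-methyl-4-oxo-4H-chromen-6-yl)methyl]-2,4-diisopropoxy-3-methylbenzoic acid
Conditions: LiOH·H2O (5 equiv), THF–MeOH–H2O, 45 °C; then 2 M HCl, THF, rt
Reagents that add atoms: lithium hydroxide, [Li+].[OH-]
Why: Ester saponification by acyl–oxygen cleavage, in which any pyrone opened by hydroxide rests as the stabilised diketone enolate and re-closes in the acidic work-up by the same cyclodehydration as in step 7.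

Step 9
Reactants: 12 5-[(5,7-dimethoxy-2-methyl-4-oxo-4H-chromen-6-yl)methyl]-2,4-diisopropoxy-3-methylbenzoic acid; 13 (R)-propylene oxide
Product: 15 (3R)-5-[(5,7-dimethoxy-2-methyl-4-oxo-4H-chromen-6-yl)methyl]-6,8-diisopropoxy-3,7-dimethylisochroman-1-one, via seco hydroxy acid 14 (not isolated)
Conditions: Pd(OAc)2 (10 mol %), N-acetyl-L-tert-leucine (20 mol %), KOAc (2 equiv), 13 (5 equiv), (CF3)2CHOH, 75 °C, sealed tube
Reagents that add atoms: none
Why: The potassium carboxylate of 12 binds divalent palladium carrying the N-acetyl amino acid ligand, and concerted metalation–deprotonation gives the five-membered palladacycle at C4a. The aryl–palladium bond then opens 13 in an SN2 manner at its CH2 terminus without a change of oxidation state (bond C4a–C4), and the alkoxide of 14 acylates on C1 (bond O2–C1), which sets divalent palladium free again. The closest known reaction type is the carboxylate-directed, palladium-catalysed ortho C–H alkylation of benzoic acids with terminal epoxides, which delivers 3,4-dihydroisocoumarins in one operation. Ring D closes by 6-exo-trig lactonisation. No stereocentre is created, since C3 is the untouched carbinol carbon of 13 and the priority order O > CH2 > CH3 is unchanged, so (R) in the epoxide is (R) in 15. Site selectivity follows from C8 carrying an isopropoxy group, which leaves C4a–H as the only ortho C–H; epoxide regiochemistry follows from the steric bias for the unsubstituted carbon; and the excess of 13 covers its loss to background opening.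

Step 10
Reactants: 15 (3R)-5-[(5,7-dimethoxy-2-methyl-4-oxo-4H-chromen-6-yl)methyl]-6,8-diisopropoxy-3,7-dimethylisochroman-1-one
Product: 16 (3R)-6,8-dihydroxy-5-[(5-hydroxy-7-methoxy-2-methyl-4-oxo-4H-chromen-6-yl)methyl]-3,7-dimethylisochroman-1-one (target)
Conditions: BCl3 (1 M in CH2Cl2, 8 equiv), CH2Cl2, −78 → 0 °C; then H2O
Reagents that add atoms: none
Why: Lewis-acid ether cleavage, in which BCl3 dealkylates the two secondary (isopropyl) aryl ethers and the carbonyl-chelated 5'-O-methyl group, while the unchelated 7'-methoxy group, the lactone and the C3–O bond (hence the R centre) are left alone.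

Compound list
1 | methyl 2,4-dihydroxy-3-methylbenzoate | COC(=O)c1ccc(O)c(C)c1O | starting material
2 | methyl 2,4-dihydroxy-5-iodo-3-methylbenzoate | COC(=O)c1cc(I)c(O)c(C)c1O | intermediate
3 | methyl 5-iodo-2,4-diisopropoxy-3-methylbenzoate | COC(=O)c1cc(I)c(OC(C)C)c(C)c1OC(C)C | intermediate
4 | 4-hydroxy-2,6-dimethoxybenzaldehyde | COc1cc(O)cc(OC)c1C=O | starting material
5 | 4-(benzyloxy)-2,6-dimethoxybenzaldehyde | COc1cc(OCc2ccccc2)cc(OC)c1C=O | intermediate
6 | [5-(methoxycarbonyl)-2,4-diisopropoxy-3-methylphenyl]magnesium chloride | COC(=O)c1cc([Mg]Cl)c(OC(C)C)c(C)c1OC(C)C | intermediate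
7 | methyl 5-{[4-(benzyloxy)-2,6-dimethoxyphenyl](hydroxy)methyl}-2,4-diisopropoxy-3-methylbenzoate (racemic) | COC(=O)c1cc(C(O)c2c(OC)cc(OCc3ccccc3)cc2OC)c(OC(C)C)c(C)c1OC(C)C | intermediate
8 | methyl 5-(4-hydroxy-2,6-dimethoxybenzyl)-2,4-diisopropoxy-3-methylbenzoate | COC(=O)c1cc(Cc2c(OC)cc(O)cc2OC)c(OC(C)C)c(C)c1OC(C)C | intermediate
9 | methyl 5-(3-acetyl-4-hydroxy-2,6-dimethoxybenzyl)-2,4-diisopropoxy-3-methylbenzoate | COC(=O)c1cc(Cc2c(OC)cc(O)c(C(C)=O)c2OC)c(OC(C)C)c(C)c1OC(C)C | intermediate
10 | methyl 5-[4-hydroxy-2,6-dimethoxy-3-(3-oxobutanoyl)benzyl]-2,4-diisopropoxy-3-methylbenzoate | COC(=O)c1cc(Cc2c(OC)cc(O)c(C(=O)CC(C)=O)c2OC)c(OC(C)C)c(C)c1OC(C)C | intermediate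
11 | methyl 5-[(5,7-dimethoxy-2-methyl-4-oxo-4H-chromen-6-yl)methyl]-2,4-diisopropoxy-3-methylbenzoate | COc1cc2oc(C)cc(=O)c2c(OC)c1Cc1cc(C(=O)OC)c(OC(C)C)c(C)c1OC(C)C | intermediate
12 | 5-[(5,7-dimethoxy-2-methyl-4-oxo-4H-chromen-6-yl)methyl]-2,4-diisopropoxy-3-methylbenzoic acid | COc1cc2oc(C)cc(=O)c2c(OC)c1Cc1cc(C(=O)O)c(OC(C)C)c(C)c1OC(C)C | intermediate
13 | (R)-propylene oxide, (2R)-2-methyloxirane | C[C@@H]1CO1 | starting material
14 | 3-[(5,7-dimethoxy-2-methyl-4-oxo-4H-chromen-6-yl)methyl]-2-[(2R)-2-hydroxypropyl]-4,6-diisopropoxy-5-methylbenzoic acid | COc1cc2oc(C)cc(=O)c2c(OC)c1Cc1c(OC(C)C)c(C)c(OC(C)C)c(C(=O)O)c1C[C@@H](C)O | intermediate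
15 | (3R)-5-[(5,7-dimethoxy-2-methyl-4-oxo-4H-chromen-6-yl)methyl]-6,8-diisopropoxy-3,7-dimethylisochroman-1-one | COc1cc2oc(C)cc(=O)c2c(OC)c1Cc1c(OC(C)C)c(C)c(OC(C)C)c2c1C[C@@H](C)OC2=O | intermediate
16 | (3R)-6,8-dihydroxy-5-[(5-hydroxy-7-methoxy-2-methyl-4-oxo-4H-chromen-6-yl)methyl]-3,7-dimethylisochroman-1-one | COc1cc2oc(C)cc(=O)c2c(O)c1Cc1c(O)c(C)c(O)c2c1C[C@@H](C)OC2=O | target

Total step count: 10.
Longest linear sequence: 9 steps (1 → 16 through steps 1, 2, 4, 5, 6, 7, 8, 9 and 10).

Steps most likely to fail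

**Step 9.** The C4a–H bond is wedged between the carboxylate and the bulky bridge. Its palladation may therefore be slower than O-alkylation of the carboxylate by the epoxide, so that the acid drains away as hydroxypropyl ester before any C–C bond forms.

The fallback sets out from 1 and returns at 15. It closes ring D before the bridge is built, on an acid whose ortho C–H has no neighbour.
- Bis-isopropylation of 1 (2-bromopropane, K2CO3, DMF) should give methyl 2,4-diisopropoxy-3-methylbenzoate F1.
- Saponification (NaOH, aq. MeOH) should give 2,4-diisopropoxy-3-methylbenzoic acid F2.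
- The same Pd(OAc)2/N-acetyl-L-tert-leucine/KOAc alkylation with 13 should pass through 2-[(2R)-2-hydroxypropyl]-4,6-diisopropoxy-5-methylbenzoic acid F3. It should lactonise to (3R)-6,8-diisopropoxy-3,7-dimethylisochroman-1-one F4.
- NIS with catalytic TFA in MeCN should iodinate the only aromatic C–H to give (3R)-5-iodo-6,8-diisopropoxy-3,7-dimethylisochroman-1-one F5.
- iPrMgCl·LiCl at −20 °C should convert this into [(3R)-6,8-diisopropoxy-3,7-dimethyl-1-oxoisochroman-5-yl]magnesium chloride F6.
- Addition of F6 to 5 should give (3R)-5-{[4-(benzyloxy)-2,6-dimethoxyphenyl](hydroxy)methyl}-6,8-diisopropoxy-3,7-dimethylisochroman-1-one F7 as a mixture of carbinol epimers.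
- Hydrogenolysis (H2, Pd/C, EtOAc–AcOH) should give (3R)-5-(4-hydroxy-2,6-dimethoxybenzyl)-6,8-diisopropoxy-3,7-dimethylisochroman-1-one F8.
- Ac2O/BF3·OEt2 should give (3R)-5-(3-acetyl-4-hydroxy-2,6-dimethoxybenzyl)-6,8-diisopropoxy-3,7-dimethylisochroman-1-one F9.
- NaH/MeOAc should give (3R)-5-[4-hydroxy-2,6-dimethoxy-3-(3-oxobutanoyl)benzyl]-6,8-diisopropoxy-3,7-dimethylisochroman-1-one F10.
- HCl in MeOH should then close ring B, and re-close the lactone should methoxide have opened it, to reach 15.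

**Step 6.** Under BF3 the electron-rich diarylmethane may undergo acid-induced scission (retro-Friedel–Crafts). The isopropyl group next to the ester may be lost, or the reaction may stall at the aryl acetate.

The fallback sets out from 8 and returns at 9. It brings in the acetyl group by cross-coupling instead of electrophilic acylation.
- NIS (1 equiv, MeCN, −20 °C) should give methyl 5-(4-hydroxy-3-iodo-2,6-dimethoxybenzyl)-2,4-diisopropoxy-3-methylbenzoate F11.
- Stille coupling with tributyl(1-ethoxyvinyl)stannane (PdCl2(PPh3)2, dioxane, 100 °C) should give methyl 5-[3-(1-ethoxyvinyl)-4-hydroxy-2,6-dimethoxybenzyl]-2,4-diisopropoxy-3-methylbenzoate F12.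
- 1 M HCl in THF should hydrolyse the enol ether to 9.

**Step 8.** The electron-rich ortho-alkoxy benzoate saponifies slowly. Prolonged exposure to hydroxide may open the pyrone and carry on to retro-Claisen loss of the new acetyl unit.

The fallback sets out from 9 and returns at 12. It moves the hydrolysis ahead of pyrone formation.
- NaOH in aqueous MeOH at reflux should convert 9, which has no base-labile ring, into 5-(3-acetyl-4-hydroxy-2,6-dimethoxybenzyl)-2,4-diisopropoxy-3-methylbenzoic acid F13.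
- Claisen condensation on its polyanion (NaH in excess, MeOAc, THF–DMF) should give 5-[4-hydroxy-2,6-dimethoxy-3-(3-oxobutanoyl)benzyl]-2,4-diisopropoxy-3-methylbenzoic acid F14.
- AcOH with catalytic H2SO4 at 80 °C should cyclodehydrate this to 12 without esterifying the acid.

Further compounds
F1 | step 9 | methyl 2,4-diisopropoxy-3-methylbenzoate | COC(=O)c1ccc(OC(C)C)c(C)c1OC(C)C
F2 | step 9 | 2,4-diisopropoxy-3-methylbenzoic acid | OC(=O)c1ccc(OC(C)C)c(C)c1OC(C)C
F3 | step 9 | 2-[(2R)-2-hydroxypropyl]-4,6-diisopropoxy-5-methylbenzoic acid | C[C@@H](O)Cc1cc(OC(C)C)c(C)c(OC(C)C)c1C(=O)O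
F4 | step 9 | (3R)-6,8-diisopropoxy-3,7-dimethylisochroman-1-one | C[C@@H]1Cc2cc(OC(C)C)c(C)c(OC(C)C)c2C(=O)O1
F5 | step 9 | (3R)-5-iodo-6,8-diisopropoxy-3,7-dimethylisochroman-1-one | C[C@@H]1Cc2c(I)c(OC(C)C)c(C)c(OC(C)C)c2C(=O)O1
F6 | step 9 | [(3R)-6,8-diisopropoxy-3,7-dimethyl-1-oxoisochroman-5-yl]magnesium chloride | C[C@@H]1Cc2c([Mg]Cl)c(OC(C)C)c(C)c(OC(C)C)c2C(=O)O1
F7 | step 9 | (3R)-5-{[4-(benzyloxy)-2,6-dimethoxyphenyl](hydroxy)methyl}-6,8-diisopropoxy-3,7-dimethylisochroman-1-one (carbinol epimers) | C[C@@H]1Cc2c(C(O)c3c(OC)cc(OCc4ccccc4)cc3OC)c(OC(C)C)c(C)c(OC(C)C)c2C(=O)O1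
F8 | step 9 | (3R)-5-(4-hydroxy-2,6-dimethoxybenzyl)-6,8-diisopropoxy-3,7-dimethylisochroman-1-one | C[C@@H]1Cc2c(Cc3c(OC)cc(O)cc3OC)c(OC(C)C)c(C)c(OC(C)C)c2C(=O)O1
F9 | step 9 | (3R)-5-(3-acetyl-4-hydroxy-2,6-dimethoxybenzyl)-6,8-diisopropoxy-3,7-dimethylisochroman-1-one | C[C@@H]1Cc2c(Cc3c(OC)cc(O)c(C(C)=O)c3OC)c(OC(C)C)c(C)c(OC(C)C)c2C(=O)O1
F10 | step 9 | (3R)-5-[4-hydroxy-2,6-dimethoxy-3-(3-oxobutanoyl)benzyl]-6,8-diisopropoxy-3,7-dimethylisochroman-1-one | C[C@@H]1Cc2c(Cc3c(OC)cc(O)c(C(=O)CC(C)=O)c3OC)c(OC(C)C)c(C)c(OC(C)C)c2C(=O)O1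
F11 | step 6 | methyl 5-(4-hydroxy-3-iodo-2,6-dimethoxybenzyl)-2,4-diisopropoxy-3-methylbenzoate | COC(=O)c1cc(Cc2c(OC)cc(O)c(I)c2OC)c(OC(C)C)c(C)c1OC(C)C
F12 | step 6 | methyl 5-[3-(1-ethoxyvinyl)-4-hydroxy-2,6-dimethoxybenzyl]-2,4-diisopropoxy-3-methylbenzoate | COC(=O)c1cc(Cc2c(OC)cc(O)c(C(=C)OCC)c2OC)c(OC(C)C)c(C)c1OC(C)C
F13 | step 8 | 5-(3-acetyl-4-hydroxy-2,6-dimethoxybenzyl)-2,4-diisopropoxy-3-methylbenzoic acid | CC(=O)c1c(O)cc(OC)c(Cc2cc(C(=O)O)c(OC(C)C)c(C)c2OC(C)C)c1OC
F14 | step 8 | 5-[4-hydroxy-2,6-dimethoxy-3-(3-oxobutanoyl)benzyl]-2,4-diisopropoxy-3-methylbenzoic acid | CC(=O)CC(=O)c1c(O)cc(OC)c(Cc2cc(C(=O)O)c(OC(C)C)c(C)c2OC(C)C)c1OC
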